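**Plan**
- Retrosynthesis: the two acyl groups are removed and the C6 carbinol is returned to an ester; the arene bonds C5–C6 and C6–C7 are then cut, which takes C6 out as a bromo(ester)carbene and leaves a fused cyclopentadiene.
- Next cuts: the C5 side-chain bond (acetate enolate plus ketone), the three bonds of a Pauson–Khand cyclopentenone, the alkyne–CH2O bond, and the allyl–quaternary-carbon bond of an enyne derived from mesityl oxide.
- Forward: the chain is assembled first, both five-membered rings close together in the Pauson–Khand step, and the benzene ring arises last by one-carbon expansion of the cyclopentadiene ring.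
- Stereochemistry: the target has no stereocentre; the ring-fusion centre (racemic), the carbinol centre (epimer mixture) and the cyclopropane centres are transient and are erased by dehydration and aromatisation.

Key step: step 10

Remark on the chemistry: locants in the Why lines are those of the indane product (C2 CMe2, C4 CH2O, C5 chain, C6 inserted carbon, C7 H, C7a ring fusion); in the names of 9–15 these atoms carry the pentalene locants 5, 3, 2, –, 1 and 6a. Compounds 9–15 and 18 are racemic, and the carbinol centre of 11–14 is carried as both epimers because it becomes sp2 in step 8.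

**Step 1**
Reactants: 1 4-methylpent-3-en-2-one (mesityl oxide); 2 allyltrimethylsilane
Product: 3 4,4-dimethylhept-6-en-2-one
Conditions: TiCl4 (1.0 equiv), CH2Cl2, −78 °C; H2O
Reagents that add atoms: none
Why: Hosomi–Sakurai conjugate allylation, in which the TiCl4-activated enone is attacked at its β-carbon by the allylsilane and the β-silyl cation loses silicon, is a reliable way to an all-carbon quaternary centre.

**Step 2**
Reactants: 3 4,4-dimethylhept-6-en-2-one
Product: 6 5,5-dimethyloct-7-en-2-yn-1-ol, via enol phosphate 4 (not isolated), via lithium acetylide 5 (not isolated)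
Conditions: LiN(iPr)2 (1.1 equiv), THF, −78 °C; ClP(O)(OEt)2, −78 → 23 °C; LiN(iPr)2 (2.3 equiv), −78 → 23 °C; (CH2O)n, 0 → 23 °C; aq NH4Cl
Reagents that add atoms: paraformaldehyde (formaldehyde), C=O
Why: In this Negishi alkyne synthesis the amide base removes a proton of the unhindered methyl group, the enolate is phosphorylated on oxygen, further base eliminates diethyl phosphate to leave the acetylide, and the acetylide should add to formaldehyde in the same flask.

**Step 3**
Reactants: 6 5,5-dimethyloct-7-en-2-yn-1-ol
Product: 7 tert-butyl[(5,5-dimethyloct-7-en-2-yn-1-yl)oxy]dimethylsilane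
Conditions: TBSCl, imidazole, DMF, 23 °C
Reagents that add atoms: tert-butyldimethylsilyl chloride, CC(C)(C)[Si](C)(C)Cl
Why: Standard silylation of a primary alcohol gives an ether that should tolerate cobalt carbonyls, enolates, hydrides and the carbenoid step.

**Step 4**
Reactants: 7 tert-butyl[(5,5-dimethyloct-7-en-2-yn-1-yl)oxy]dimethylsilane
Product: 9 3-(tert-butyldimethylsilyloxymethyl)-5,5-dimethyl-4,5,6,6a-tetrahydropentalen-2(1H)-one (racemic), via dicobalt hexacarbonyl alkyne complex 8 (not isolated)
Conditions: Co2(CO)8 (1.1 equiv), CH2Cl2, 23 °C; N-methylmorpholine N-oxide (8 equiv), 0 → 23 °C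
Reagents that add atoms: dicobalt octacarbonyl, O=C=[Co](=C=O)(=C=O)(=C=O)[Co](=C=O)(=C=O)(=C=O)=C=O
Why: The intramolecular Pauson–Khand [2+2+1] cycloaddition, promoted by the amine N-oxide and helped by the gem-dimethyl group, should place the alkyne substituent next to the new ketone and form the single ring-fusion stereocentre as a racemate.

**Step 5**
Reactants: 9 3-(tert-butyldimethylsilyloxymethyl)-5,5-dimethyl-4,5,6,6a-tetrahydropentalen-2(1H)-one; 10 ethyl acetate
Product: 11 ethyl 2-[3-(tert-butyldimethylsilyloxymethyl)-2-hydroxy-5,5-dimethyl-1,2,4,5,6,6a-hexahydropentalen-2-yl]acetate (both carbinol epimers)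
Conditions: LiN(iPr)2, EtOAc, THF, −78 °C; then 9, −78 °C; AcOH quench at −78 °C
Reagents that add atoms: none
Why: Aldol-type 1,2-addition of the lithium enolate of ethyl acetate to the carbonyl of a β,β-disubstituted enone is the kinetic course at −78 °C, and the uncontrolled carbinol centre is of no consequence.

**Step 6**
Reactants: 11 ethyl 2-[3-(tert-butyldimethylsilyloxymethyl)-2-hydroxy-5,5-dimethyl-1,2,4,5,6,6a-hexahydropentalen-2-yl]acetate
Product: 12 3-(tert-butyldimethylsilyloxymethyl)-2-(2-hydroxyethyl)-5,5-dimethyl-1,2,4,5,6,6a-hexahydropentalen-2-ol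
Conditions: LiAlH4 (excess, 11 added to the hydride), THF, 0 °C; H2O, aq NaOH
Reagents that add atoms: none
Why: Hydride reduction of the ester to the primary alcohol is fast at 0 °C, which should outrun retro-aldol cleavage of the tertiary alkoxide.

**Step 7**
Reactants: 12 3-(tert-butyldimethylsilyloxymethyl)-2-(2-hydroxyethyl)-5,5-dimethyl-1,2,4,5,6,6a-hexahydropentalen-2-ol
Product: 13 3-(tert-butyldimethylsilyloxymethyl)-2-(2-chloroethyl)-5,5-dimethyl-1,2,4,5,6,6a-hexahydropentalen-2-ol
Conditions: PPh3, N-chlorosuccinimide, CH2Cl2, −20 → 0 °C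
Reagents that add atoms: N-chlorosuccinimide, O=C1CCC(=O)N1Cl
Why: In this Appel-type chlorination only the primary hydroxyl can be activated on phosphorus and displaced by chloride in an SN2 step, so the hindered tertiary allylic hydroxyl should stay.

**Step 8**
Reactants: 13 3-(tert-butyldimethylsilyloxymethyl)-2-(2-chloroethyl)-5,5-dimethyl-1,2,4,5,6,6a-hexahydropentalen-2-ol
Product: 15 3-(tert-butyldimethylsilyloxymethyl)-2-(2-chloroethyl)-5,5-dimethyl-4,5,6,6a-tetrahydropentalene (racemic), via tertiary sulfamate 14 (not isolated)
Conditions: Burgess reagent (MeO2CN–SO2N+Et3, 1.5 equiv), THF–toluene, 0 °C; cold filtration through Florisil with pentane; solution kept at −78 °C and used within the hour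
Reagents that add atoms: none
Why: Burgess dehydration proceeds by syn β-elimination (Ei) from the sulfamate, for which only the ring hydrogen at C7 and the side-chain methylene are in reach, and five-membered rings favour the endocyclic course that gives the cyclopentadiene with the C7a hydrogen left in place.

**Step 9**
Reactants: 16 ethyl diazoacetate
Product: 17 ethyl bromodiazoacetate
Conditions: N-bromosuccinimide (1.1 equiv), DBU (1.4 equiv), CH2Cl2, 0 °C, 5 min; cold filtration through silica; solution used at once
Reagents that add atoms: N-bromosuccinimide, O=C1CCC(=O)N1Br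
Why: Deprotonation of the diazoacetate by DBU and electrophilic bromination at the diazo carbon is the established preparation of the thermally labile halodiazoacetates.

**Step 10**
Reactants: 15 3-(tert-butyldimethylsilyloxymethyl)-2-(2-chloroethyl)-5,5-dimethyl-4,5,6,6a-tetrahydropentalene; 17 ethyl bromodiazoacetate
Product: 19 ethyl 4-(tert-butyldimethylsilyloxymethyl)-5-(2-chloroethyl)-2,2-dimethylindane-6-carboxylate, via endo-bromocyclopropane 18 (not isolated)
Conditions: Rh2(esp)2 (2 mol %; esp = α,α,α′,α′-tetramethyl-1,3-benzenedipropanoate), Cs2CO3 (1.5 equiv), 17 (1.6 equiv, cold CH2Cl2 solution added over 20 min), toluene, 0 → 23 °C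
Reagents that add atoms: none
Why: Proposed new method: the rhodium-bound bromo(ethoxycarbonyl)carbene should add in a [2+1] sense to the trisubstituted C5=C7 bond of 15 with the ester exo and the bromine endo, and the endo C–Br bond of 18 then ionises with disrotatory cyclopropyl-to-allyl opening of the C5–C7 bond to a cation that is the C7a-protonated σ-complex of the arene, which gives up that proton to Cs2CO3. The closest known reactions are the dirhodium-catalysed cyclopropanation and ring expansion of indenes and indoles with ethyl halodiazoacetates and the dihalocarbene conversion of cyclopentadienes into halobenzenes, so a fused, non-benzo cyclopentadiene is the new substrate class. The six-membered ring is not closed by a cyclisation: it arises by insertion of C6 between C5 and C7 (cheletropic addition, then electrocyclic cleavage of the shared bond), so both new bonds, C5–C6 and C6–C7, are made in the cyclopropanation. The stereocentres of 18 and C7a are transient, and only the endo position of bromine matters; it follows from the preference of the ester for the exo side, as is usual for acceptor carbenoids on cyclic alkenes. The step needs site selectivity for C5=C7 over the tetrasubstituted C3a=C4 bond, which the steric demand of the dirhodium carbenoid and the shielding of C4 by its silyloxymethyl group should secure, and it needs the double bonds to stay in place, which the cold and immediate use of 15 and the mild base provide.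

**Step 11**
Reactants: 19 ethyl 4-(tert-butyldimethylsilyloxymethyl)-5-(2-chloroethyl)-2,2-dimethylindane-6-carboxylate
Product: 20 [4-(tert-butyldimethylsilyloxymethyl)-5-(2-chloroethyl)-2,2-dimethylindan-6-yl]methanol
Conditions: iBu2AlH (2.5 equiv), CH2Cl2, −78 → 0 °C; aq Rochelle salt
Reagents that add atoms: none
Why: The aluminium hydride reduces the aryl ester to the benzylic alcohol at low temperature and should leave the primary alkyl chloride and the silyl ether untouched.

**Step 12**
Reactants: 20 [4-(tert-butyldimethylsilyloxymethyl)-5-(2-chloroethyl)-2,2-dimethylindan-6-yl]methanol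
Product: 21 [4-(tert-butyldimethylsilyloxymethyl)-5-(2-chloroethyl)-2,2-dimethylindan-6-yl]methyl butanoate
Conditions: (PrCO)2O, Et3N, DMAP (cat.), CH2Cl2, 0 °C
Reagents that add atoms: butanoic anhydride, CCCC(=O)OC(=O)CCC
Why: DMAP-catalysed acylation of the primary benzylic alcohol is fast under conditions that form no free alkoxide able to close onto the chloroethyl chain.

**Step 13**
Reactants: 21 [4-(tert-butyldimethylsilyloxymethyl)-5-(2-chloroethyl)-2,2-dimethylindan-6-yl]methyl butanoate
Product: 22 [5-(2-chloroethyl)-4-(hydroxymethyl)-2,2-dimethylindan-6-yl]methyl butanoate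
Conditions: HF·pyridine, THF–pyridine, 0 → 23 °C
Reagents that add atoms: none
Why: Fluoride cleavage of the primary silyl ether under buffered acidic conditions avoids a free alkoxide, which could displace the neighbouring chloride to an isochromane or attack the butanoate.

**Step 14**
Reactants: 22 [5-(2-chloroethyl)-4-(hydroxymethyl)-2,2-dimethylindan-6-yl]methyl butanoate
Product: 23 [4-(acetoxymethyl)-5-(2-chloroethyl)-2,2-dimethylindan-6-yl]methyl butanoate (CNP0321917.0)
Conditions: Ac2O, pyridine, DMAP (cat.), CH2Cl2, 0 → 23 °C
Reagents that add atoms: acetic anhydride, CC(=O)OC(C)=O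
Why: DMAP-catalysed acetylation of the remaining primary alcohol should give the target without touching the butanoate or the chloride.

**Compound list**
1 | 4-methylpent-3-en-2-one (mesityl oxide) | CC(=O)C=C(C)C | starting material
2 | allyltrimethylsilane | C=CC[Si](C)(C)C | starting material
3 | 4,4-dimethylhept-6-en-2-one | CC(=O)CC(C)(C)CC=C | intermediate
4 | diethyl 4,4-dimethylhepta-1,6-dien-2-yl phosphate | C=C(OP(=O)(OCC)OCC)CC(C)(C)CC=C | intermediate
5 | lithium 4,4-dimethylhept-6-en-1-yn-1-ide | [Li]C#CCC(C)(C)CC=C | intermediate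
6 | 5,5-dimethyloct-7-en-2-yn-1-ol | OCC#CCC(C)(C)CC=C | intermediate
7 | tert-butyl[(5,5-dimethyloct-7-en-2-yn-1-yl)oxy]dimethylsilane | C=CCC(C)(C)CC#CCO[Si](C)(C)C(C)(C)C | intermediate
8 | hexacarbonyldicobalt complex of alkyne 7 (dicobaltatetrahedrane) | C=CCC(C)(C)CC12C3(CO[Si](C)(C)C(C)(C)C)[Co]1(=C=O)(=C=O)(=C=O)[Co]23(=C=O)(=C=O)=C=O | intermediate
9 | 3-(tert-butyldimethylsilyloxymethyl)-5,5-dimethyl-4,5,6,6a-tetrahydropentalen-2(1H)-one, racemic, (6aS) enantiomer drawn | O=C1C[C@@H]2CC(C)(C)CC2=C1CO[Si](C)(C)C(C)(C)C | intermediate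
10 | ethyl acetate | CCOC(C)=O | starting material
11 | ethyl 2-[3-(tert-butyldimethylsilyloxymethyl)-2-hydroxy-5,5-dimethyl-1,2,4,5,6,6a-hexahydropentalen-2-yl]acetate, racemic, both C-2 epimers, (6aS) drawn | CCOC(=O)CC1(O)C[C@@H]2CC(C)(C)CC2=C1CO[Si](C)(C)C(C)(C)C | intermediate
12 | 3-(tert-butyldimethylsilyloxymethyl)-2-(2-hydroxyethyl)-5,5-dimethyl-1,2,4,5,6,6a-hexahydropentalen-2-ol, racemic, both C-2 epimers | OCCC1(O)C[C@@H]2CC(C)(C)CC2=C1CO[Si](C)(C)C(C)(C)C | intermediate
13 | 3-(tert-butyldimethylsilyloxymethyl)-2-(2-chloroethyl)-5,5-dimethyl-1,2,4,5,6,6a-hexahydropentalen-2-ol, racemic, both C-2 epimers | ClCCC1(O)C[C@@H]2CC(C)(C)CC2=C1CO[Si](C)(C)C(C)(C)C | intermediate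
14 | triethylammonium salt of the N-(methoxycarbonyl)sulfamate ester of 13 | COC(=O)[N-]S(=O)(=O)OC1(CCCl)C[C@@H]2CC(C)(C)CC2=C1CO[Si](C)(C)C(C)(C)C.CC[NH+](CC)CC | intermediate
15 | 3-(tert-butyldimethylsilyloxymethyl)-2-(2-chloroethyl)-5,5-dimethyl-4,5,6,6a-tetrahydropentalene, racemic, (6aS) enantiomer drawn | ClCCC1=C[C@@H]2CC(C)(C)CC2=C1CO[Si](C)(C)C(C)(C)C | intermediate
16 | ethyl diazoacetate | CCOC(=O)C=[N+]=[N-] | starting material
17 | ethyl bromodiazoacetate | CCOC(=O)C(Br)=[N+]=[N-] | intermediate
18 | ethyl bromocyclopropanecarboxylate adduct across the C1=C2 bond of 15, racemic, cyclopropane on the face of H-6a, bromine endo over the five-membered ring, ester exo | CCOC(=O)[C@]1(Br)[C@H]2[C@@H]3CC(C)(C)CC3=C(CO[Si](C)(C)C(C)(C)C)[C@@]12CCCl | intermediate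
19 | ethyl 4-(tert-butyldimethylsilyloxymethyl)-5-(2-chloroethyl)-2,2-dimethylindane-6-carboxylate | CCOC(=O)c1cc2c(c(CO[Si](C)(C)C(C)(C)C)c1CCCl)CC(C)(C)C2 | intermediate
20 | [4-(tert-butyldimethylsilyloxymethyl)-5-(2-chloroethyl)-2,2-dimethylindan-6-yl]methanol | OCc1cc2c(c(CO[Si](C)(C)C(C)(C)C)c1CCCl)CC(C)(C)C2 | intermediate
21 | [4-(tert-butyldimethylsilyloxymethyl)-5-(2-chloroethyl)-2,2-dimethylindan-6-yl]methyl butanoate | CCCC(=O)OCc1cc2c(c(CO[Si](C)(C)C(C)(C)C)c1CCCl)CC(C)(C)C2 | intermediate
22 | [5-(2-chloroethyl)-4-(hydroxymethyl)-2,2-dimethylindan-6-yl]methyl butanoate | CCCC(=O)OCc1cc2c(c(CO)c1CCCl)CC(C)(C)C2 | intermediate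
23 | [4-(acetoxymethyl)-5-(2-chloroethyl)-2,2-dimethylindan-6-yl]methyl butanoate (CNP0321917.0) | CCCC(=O)OCc1cc2c(c(COC(C)=O)c1CCCl)CC(C)(C)C2 | target

**Step count**
Total: 14 steps. Longest linear sequence: 13 steps (steps 1–8 and 10–14, from mesityl oxide); step 9 is a one-step side branch.

**Steps most likely to fail**

1. Step 10 (proposed method). The carbenoid may add to the tetrasubstituted C3a=C4 bond or dimerise, a cyclopropane with exo bromine would not open, and the diene may shift its double bonds before it is trapped. The fallback uses known chemistry and sets out from 15. Bromoform and KOtBu in pentane at −20 °C generate dibromocarbene; bromoform is the stronger acid, so the alkylated cyclopentadiene should not be deprotonated. Addition across C5=C7 should give the 6,6-dibromobicyclo[3.1.0]hexene adduct F1, which always has an endo bromine and should open with loss of HBr to 6-bromo-4-(tert-butyldimethylsilyloxymethyl)-5-(2-chloroethyl)-2,2-dimethylindane F2. Ethoxycarbonylation of this aryl bromide with Pd(OAc)2, 1,1′-bis(diphenylphosphino)ferrocene, CO (1 atm), EtOH and Et3N at 80 °C should then return the route at 19, the alkyl chloride being inert to this catalyst.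

2. Step 8. Proton loss may go toward the ring fusion or the side chain instead of C7, the sulfamate may transpose allylically, and 1,5-hydrogen shifts may move the double bonds on warming. The fallback fixes the C5=C7 double bond by kinetic enolisation instead of elimination and sets out from 9.
   - LiN(iPr)2 and Me3SiCl in THF at −78 °C should remove a C7 proton and give the cross-conjugated 2-trimethylsilyloxy diene F3.
   - F3 is treated with 17 under the conditions of step 10. The electron-rich enol ether bond should take up the carbenoid and expand in the manner known for halocarbene ring expansion of silyl enol ethers. A K2CO3/MeOH work-up should leave ethyl 4-(tert-butyldimethylsilyloxymethyl)-5-hydroxy-2,2-dimethylindane-6-carboxylate F4.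
   - Tf2O and pyridine should give the aryl triflate F5.
   - Suzuki coupling with potassium vinyltrifluoroborate (Pd(dppf)Cl2, Cs2CO3, THF–H2O, 80 °C) should give the 5-vinyl ester F6.
   - 9-BBN followed by NaBO3·4H2O should give the 5-(2-hydroxyethyl) ester F7, which is chlorinated at once to forestall lactonisation.
   - PPh3 and N-chlorosuccinimide, as in step 7, should bring the route back at 19.

3. Step 5. The ester enolate may act as a base and enolise the enone at C7 or at the γ-positions, and the aldolate may revert during quench. The fallback sets out from 9. Vinylmagnesium bromide with CeCl3 in THF at −78 °C, a weakly basic organocerium addition, should give the tertiary 2-vinyl carbinol F8. Hydroboration of the monosubstituted alkene with 9-BBN in THF, followed by NaOH and H2O2, should then give diol 12, where the route is rejoined.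

**Further compounds**
F1 | step 10 | 6,6-dibromobicyclo[3.1.0]hexene adduct of dibromocarbene across the C1=C2 bond of 15 | BrC1(Br)[C@H]2[C@@H]3CC(C)(C)CC3=C(CO[Si](C)(C)C(C)(C)C)[C@@]12CCCl
F2 | step 10 | 6-bromo-4-(tert-butyldimethylsilyloxymethyl)-5-(2-chloroethyl)-2,2-dimethylindane | Brc1cc2c(c(CO[Si](C)(C)C(C)(C)C)c1CCCl)CC(C)(C)C2
F3 | step 8 | 3-(tert-butyldimethylsilyloxymethyl)-5,5-dimethyl-2-(trimethylsilyloxy)-4,5,6,6a-tetrahydropentalene | C[Si](C)(C)OC1=C[C@@H]2CC(C)(C)CC2=C1CO[Si](C)(C)C(C)(C)C
F4 | step 8 | ethyl 4-(tert-butyldimethylsilyloxymethyl)-5-hydroxy-2,2-dimethylindane-6-carboxylate | CCOC(=O)c1cc2c(c(CO[Si](C)(C)C(C)(C)C)c1O)CC(C)(C)C2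
F5 | step 8 | ethyl 4-(tert-butyldimethylsilyloxymethyl)-2,2-dimethyl-5-(trifluoromethylsulfonyloxy)indane-6-carboxylate | CCOC(=O)c1cc2c(c(CO[Si](C)(C)C(C)(C)C)c1OS(=O)(=O)C(F)(F)F)CC(C)(C)C2
F6 | step 8 | ethyl 4-(tert-butyldimethylsilyloxymethyl)-5-ethenyl-2,2-dimethylindane-6-carboxylate | CCOC(=O)c1cc2c(c(CO[Si](C)(C)C(C)(C)C)c1C=C)CC(C)(C)C2
F7 | step 8 | ethyl 4-(tert-butyldimethylsilyloxymethyl)-5-(2-hydroxyethyl)-2,2-dimethylindane-6-carboxylate | CCOC(=O)c1cc2c(c(CO[Si](C)(C)C(C)(C)C)c1CCO)CC(C)(C)C2
F8 | step 5 | 3-(tert-butyldimethylsilyloxymethyl)-2-ethenyl-5,5-dimethyl-1,2,4,5,6,6a-hexahydropentalen-2-ol | C=CC1(O)C[C@@H]2CC(C)(C)CC2=C1CO[Si](C)(C)C(C)(C)C
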